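**Retrosynthetic overview**

- The target is cut at the bond between ring B and the linker carbon C(=CH2): a Weinreb amide on the ring A side is acylated by a 4-silyloxycyclohexyl Grignard reagent and the resulting ketone is methylenated. The bromohydrin of ring B goes back to a 4-substituted cyclohexanone (chiral-base desymmetrisation, α-bromination, methyl addition).
- In ring A the isopropenyl group goes back to an acetyl group and the oxirane to the ring alkene. The oxygen is delivered syn to the C3 side chain by iodolactonisation of the CH2CO2H arm followed by methanolysis.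
- The strategy rests on ring A: without the oxirane it is a 1-methylcyclohexene whose C3 carries the linker CH2 and whose C4 carries the isopropenyl carbon. This is the "ortho/para" adduct of methyl (E)-5-methylhexa-3,5-dienoate and methyl vinyl ketone; the asymmetric Diels–Alder reaction forms C3–C4 and C5–C6 and sets the first two stereocentres.
- Order of ring formation: ring A (step 3), then the oxirane on ring A (steps 5–6); ring B arrives as a preformed cyclohexane (step 10) and is functionalised last.

Key step: step 3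

Remark: the 4-silyloxycyclohexyl unit (compounds 15–20) is carried as a cis/trans mixture; this has no consequence because its carbinol carbon becomes the ketone carbon of 21.

**Route**

Step 1
Reactants: 1 3-methylbut-2-enal; 2 trimethyl phosphonoacetate
Product: 3 methyl (2E)-5-methylhexa-2,4-dienoate
Conditions: NaH, THF, 0 °C to rt
Reagents that add atoms: none
Why: Horner–Wadsworth–Emmons olefination of an enal with a stabilised phosphonate anion should give the (2E)-dienoate.

Step 2
Reactants: 3 methyl (2E)-5-methylhexa-2,4-dienoate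
Product: 5 methyl (3E)-5-methylhexa-3,5-dienoate, via lithium trienolate 4 (not isolated)
Conditions: LiN(iPr)2 (1.2 equiv), THF/DMPU, -78 °C; then inverse quench into AcOH/THF, -78 °C
Reagents that add atoms: none
Why: Deconjugative protonation: removal of a proton from a C5 methyl group gives the extended enolate, and kinetic protonation at the α-carbon should give the skipped ester, with the 3,4-double bond E because it derives from the s-trans C3–C4 conformer of 3.

Step 3
Reactants: 5 methyl (3E)-5-methylhexa-3,5-dienoate; 6 methyl vinyl ketone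
Product: 7 methyl 2-[(1S,6R)-6-acetyl-3-methylcyclohex-2-en-1-yl]acetate (acetyl cis to the CH2CO2Me arm)
Conditions: (S)-3,3-diphenyl-1-(2-methylphenyl)tetrahydro-1H,3H-pyrrolo[1,2-c][1,3,2]oxazaborole (C24H24BNO, 20 mol%) activated with HN(SO2CF3)2 (17 mol%), 6 (2 equiv), CH2Cl2, -78 to -40 °C
Reagents that add atoms: none
Why: The s-cis diene 5 adds in a concerted, asynchronous [4+2] cycloaddition to methyl vinyl ketone held on the cationic boron through its carbonyl oxygen (s-trans enone, α-C–H···O contact to the ring oxygen), the closest known reaction type being the oxazaborolidinium-catalysed Diels–Alder reaction of enones with acyclic 1,3-dienes. Ring A closes in one six-membered [4+2] closure that forms the bond between the two future substituted methines (C3–C4 of ring A) and the bond between the two ring methylenes (C5–C6). The stereocentre at the acetyl-bearing carbon is set by the catalyst, whose phenyl group should shield the Re face of the bound enone α-carbon so that the diene adds to the Si face; the mirror-image catalyst from (R)-diphenylprolinol is used if the sense proves opposite. The stereocentre at the side-chain methine follows from the endo transition state and the E geometry of the diene, which place acetyl and CH2CO2Me cis. The step needs regio-, endo- and facial selectivity: the 1-alkyl and 3-methyl groups of the diene both make the unsubstituted diene terminus the most nucleophilic, so the "ortho" and "para" preferences coincide, Lewis-acid activation enforces the endo approach, and the ester arm is a weaker Lewis base than the ketone and should not divert the catalyst.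

Step 4
Reactants: 7 methyl 2-[(1S,6R)-6-acetyl-3-methylcyclohex-2-en-1-yl]acetate
Product: 9 2-[(1S,6S)-6-acetyl-3-methylcyclohex-2-en-1-yl]acetic acid (acetyl trans to the CH2CO2H arm), via lithium cis-keto carboxylate 8 (not isolated)
Conditions: LiOH (3 equiv), THF/MeOH/H2O, rt then 40 °C; 1 M HCl to pH 3, 0 °C
Reagents that add atoms: lithium hydroxide, [Li+].[OH-]
Why: Saponification gives a carboxylate that cannot undergo Claisen condensation with the methyl ketone, and hydroxide-mediated enolisation then equilibrates the acetyl-bearing carbon towards the trans (diequatorial) isomer; the equilibrium is not expected to be complete, and residual cis acid is removed in step 5 and returned to this step.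

Step 5
Reactants: 9 2-[(1S,6S)-6-acetyl-3-methylcyclohex-2-en-1-yl]acetic acid
Product: 10 (3aR,4S,7R,7aR)-4-acetyl-7-iodo-7-methylhexahydro-1-benzofuran-2(3H)-one
Conditions: I2 (2 equiv), KI, NaHCO3, CH2Cl2/H2O, 0 °C, dark; aq Na2S2O3
Reagents that add atoms: iodine, II
Why: Iodolactonisation: the carboxylate can reach the ring alkene only on the face that carries the side chain and opens the iodonium ion at the adjacent secondary carbon in a 5-exo, trans-diaxial manner, giving the cis-fused γ-lactone with oxygen syn to the side chain and the tertiary iodide anti; the cis-keto acid would have to place its acetyl group 1,3-diaxial to the new C–O bond, should cyclise more slowly and stays in the bicarbonate phase.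

Step 6
Reactants: 10 (3aR,4S,7R,7aR)-4-acetyl-7-iodo-7-methylhexahydro-1-benzofuran-2(3H)-one
Product: 12 methyl 2-[(1R,2R,3S,6S)-3-acetyl-6-methyl-7-oxabicyclo[4.1.0]heptan-2-yl]acetate, via iodohydrin ester 11 (not isolated)
Conditions: K2CO3 (2 equiv), MeOH, 0 °C to rt
Reagents that add atoms: methanol, CO
Why: Methanolysis of the lactone frees the secondary alkoxide trans-diaxial to the tertiary iodide, and intramolecular displacement with inversion closes the oxirane on the face syn to the CH2CO2Me arm, while the basic medium keeps the acetyl centre at its trans equilibrium position.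

Step 7
Reactants: 12 methyl 2-[(1R,2R,3S,6S)-3-acetyl-6-methyl-7-oxabicyclo[4.1.0]heptan-2-yl]acetate
Product: 13 methyl 2-[(1R,2R,3S,6S)-6-methyl-3-(prop-1-en-2-yl)-7-oxabicyclo[4.1.0]heptan-2-yl]acetate
Conditions: Ph3PCH3Br (2.0 equiv), KN(SiMe3)2 (1.8 equiv), THF, 0 °C; then 12, -78 to 0 °C
Reagents that add atoms: methyltriphenylphosphonium bromide, C[P+](c1ccccc1)(c1ccccc1)c1ccccc1.[Br-]
Why: Wittig methylenation is selective for the methyl ketone over the ester and the oxirane, and an ylide free of excess base should limit enolisation (epimerisation or Claisen-type closure onto the ester).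

Step 8
Reactants: 13 methyl 2-[(1R,2R,3S,6S)-6-methyl-3-(prop-1-en-2-yl)-7-oxabicyclo[4.1.0]heptan-2-yl]acetate
Product: 14 N-methoxy-N-methyl-2-[(1R,2R,3S,6S)-6-methyl-3-(prop-1-en-2-yl)-7-oxabicyclo[4.1.0]heptan-2-yl]acetamide
Conditions: MeNH(OMe)·HCl (2.5 equiv), iPrMgCl (5 equiv), THF, -20 to 0 °C; aq NH4Cl
Reagents that add atoms: N,O-dimethylhydroxylamine hydrochloride, CNOC.Cl
Why: Direct aminolysis of the unhindered methyl ester by the chloromagnesium amide of N,O-dimethylhydroxylamine gives the Weinreb amide at a temperature at which the trisubstituted oxirane should not be opened.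

Step 9
Reactants: 15 4-[(tert-butyldimethylsilyl)oxy]cyclohexan-1-ol (cis/trans mixture)
Product: 16 [(4-bromocyclohexyl)oxy](tert-butyl)dimethylsilane (cis/trans mixture)
Conditions: CBr4, PPh3, CH2Cl2, 0 °C to rt
Reagents that add atoms: carbon tetrabromide, BrC(Br)(Br)Br
Why: Appel bromination of a secondary alcohol under neutral conditions that leave the silyl ether intact.

Step 10
Reactants: 14 N-methoxy-N-methyl-2-[(1R,2R,3S,6S)-6-methyl-3-(prop-1-en-2-yl)-7-oxabicyclo[4.1.0]heptan-2-yl]acetamide; 16 [(4-bromocyclohexyl)oxy](tert-butyl)dimethylsilane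
Product: 18 1-{4-[(tert-butyldimethylsilyl)oxy]cyclohexyl}-2-[(1R,2R,3S,6S)-6-methyl-3-(prop-1-en-2-yl)-7-oxabicyclo[4.1.0]heptan-2-yl]ethan-1-one, via Grignard reagent 17 (not isolated)
Conditions: 16, Mg turnings (I2-activated), THF, rt to 40 °C; then 14, THF, -20 to 0 °C; aq NH4Cl
Reagents that add atoms: none
Why: Grignard acylation of a Weinreb amide, in which the chelated tetrahedral intermediate stops the addition at the ketone stage; at low temperature in THF the oxirane should survive.

Step 11
Reactants: 18 1-{4-[(tert-butyldimethylsilyl)oxy]cyclohexyl}-2-[(1R,2R,3S,6S)-6-methyl-3-(prop-1-en-2-yl)-7-oxabicyclo[4.1.0]heptan-2-yl]ethan-1-one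
Product: 19 tert-butyldimethyl[(4-{3-[(1R,2R,3S,6S)-6-methyl-3-(prop-1-en-2-yl)-7-oxabicyclo[4.1.0]heptan-2-yl]prop-1-en-2-yl}cyclohexyl)oxy]silane
Conditions: Ph3PCH3Br (3 equiv), KN(SiMe3)2 (2.8 equiv), THF, 0 to 50 °C
Reagents that add atoms: methyltriphenylphosphonium bromide, C[P+](c1ccccc1)(c1ccccc1)c1ccccc1.[Br-]
Why: Wittig methylenation of the α-branched ketone installs the 1,1-disubstituted linker alkene, and enolisation has no stereochemical cost because neither α-carbon carries stereochemical information needed later.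

Step 12
Reactants: 19 tert-butyldimethyl[(4-{3-[(1R,2R,3S,6S)-6-methyl-3-(prop-1-en-2-yl)-7-oxabicyclo[4.1.0]heptan-2-yl]prop-1-en-2-yl}cyclohexyl)oxy]silane
Product: 20 4-{3-[(1R,2R,3S,6S)-6-methyl-3-(prop-1-en-2-yl)-7-oxabicyclo[4.1.0]heptan-2-yl]prop-1-en-2-yl}cyclohexan-1-ol
Conditions: Bu4NF, THF, rt
Reagents that add atoms: none
Why: Fluoride-mediated cleavage of the silyl ether leaves the oxirane and the alkenes untouched.

Step 13
Reactants: 20 4-{3-[(1R,2R,3S,6S)-6-methyl-3-(prop-1-en-2-yl)-7-oxabicyclo[4.1.0]heptan-2-yl]prop-1-en-2-yl}cyclohexan-1-ol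
Product: 21 4-{3-[(1R,2R,3S,6S)-6-methyl-3-(prop-1-en-2-yl)-7-oxabicyclo[4.1.0]heptan-2-yl]prop-1-en-2-yl}cyclohexan-1-one
Conditions: Dess–Martin periodinane (C13H13IO8), NaHCO3, CH2Cl2, 0 °C to rt
Reagents that add atoms: none
Why: Buffered Dess–Martin oxidation converts both alcohol epimers into the same 4-substituted cyclohexanone without acid that would endanger the oxirane.

Step 14
Reactants: 21 4-{3-[(1R,2R,3S,6S)-6-methyl-3-(prop-1-en-2-yl)-7-oxabicyclo[4.1.0]heptan-2-yl]prop-1-en-2-yl}cyclohexan-1-one
Product: 23 trimethyl{[(4R)-4-{3-[(1R,2R,3S,6S)-6-methyl-3-(prop-1-en-2-yl)-7-oxabicyclo[4.1.0]heptan-2-yl]prop-1-en-2-yl}cyclohex-1-en-1-yl]oxy}silane, via lithium enolate 22 (not isolated)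
Conditions: (S,S)-bis(1-phenylethyl)amine, nBuLi, LiCl, THF, -78 °C; Me3SiCl (in situ quench), then 21, -78 °C; Et3N, aq NaHCO3, filtration through deactivated silica
Reagents that add atoms: chlorotrimethylsilane, C[Si](C)(C)Cl
Why: Group-selective deprotonation of a 4-substituted cyclohexanone by a chiral lithium amide with internal silyl chloride quench: the base distinguishes the two axial α-protons, and by analogy with 4-alkylcyclohexanones the (S,S) base should give the (4R) enol ether (the (R,R) base is used if the sense proves opposite), ring A being too remote to interfere.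

Step 15
Reactants: 23 trimethyl{[(4R)-4-{3-[(1R,2R,3S,6S)-6-methyl-3-(prop-1-en-2-yl)-7-oxabicyclo[4.1.0]heptan-2-yl]prop-1-en-2-yl}cyclohex-1-en-1-yl]oxy}silane
Product: 25 (2R,4R)-2-bromo-4-{3-[(1R,2R,3S,6S)-6-methyl-3-(prop-1-en-2-yl)-7-oxabicyclo[4.1.0]heptan-2-yl]prop-1-en-2-yl}cyclohexan-1-one (bromine equatorial, cis to the C4 substituent), via trans bromoketone 24 (not isolated)
Conditions: NBS (1.05 equiv), THF, -78 °C; then Bu4NBr (0.3 equiv), MeCN, rt; chromatography, trans isomer returned to the equilibration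
Reagents that add atoms: N-bromosuccinimide, O=C1CCC(=O)N1Br
Why: Regiospecific bromination of the silyl enol ether fixes which α-carbon carries bromine (axial attack, trans isomer first), and degenerate SN2 exchange with bromide ion in a polar aprotic medium then epimerises only the C–Br centre towards the more polar equatorial bromide, which is cis to the ring substituent; the preference is expected to be moderate, hence the recycling.

Step 16
Reactants: 25 (2R,4R)-2-bromo-4-{3-[(1R,2R,3S,6S)-6-methyl-3-(prop-1-en-2-yl)-7-oxabicyclo[4.1.0]heptan-2-yl]prop-1-en-2-yl}cyclohexan-1-one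
Product: 26 (1S,2R,4R)-2-bromo-1-methyl-4-{3-[(1R,2R,3S,6S)-6-methyl-3-(prop-1-en-2-yl)-7-oxabicyclo[4.1.0]heptan-2-yl]prop-1-en-2-yl}cyclohexan-1-ol (CNP0213097.1)
Conditions: MeMgBr (3 equiv), CeCl3 (3 equiv), THF, -78 °C; aq NH4Cl at -78 °C
Reagents that add atoms: methylmagnesium bromide, C[Mg]Br
Why: 1,2-Addition of the weakly basic methylcerium reagent to the α-bromo ketone should occur on the carbonyl face anti to the C–Br bond (Cornforth/polar Felkin–Anh), which is also the equatorial trajectory, giving equatorial methyl and axial hydroxyl cis to bromine; a cis bromohydrin alkoxide cannot close to an oxirane.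

**Compound list**

1 | 3-methylbut-2-enal | CC(C)=CC=O | starting material
2 | trimethyl phosphonoacetate | COC(=O)CP(=O)(OC)OC | starting material
3 | methyl (2E)-5-methylhexa-2,4-dienoate | COC(=O)/C=C/C=C(C)C | intermediate
4 | lithium (3E)-1-methoxy-5-methylhexa-1,3,5-trien-1-olate | [Li+].[O-]C(OC)=C/C=C/C(C)=C | intermediate (not isolated)
5 | methyl (3E)-5-methylhexa-3,5-dienoate | COC(=O)C/C=C/C(C)=C | intermediate
6 | methyl vinyl ketone | CC(=O)C=C | starting material
7 | methyl 2-[(1S,6R)-6-acetyl-3-methylcyclohex-2-en-1-yl]acetate (cis) | COC(=O)C[C@@H]1[C@H](C(C)=O)CCC(C)=C1 | intermediate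
8 | lithium 2-[(1S,6R)-6-acetyl-3-methylcyclohex-2-en-1-yl]acetate | [Li+].[O-]C(=O)C[C@@H]1[C@H](C(C)=O)CCC(C)=C1 | intermediate (not isolated)
9 | 2-[(1S,6S)-6-acetyl-3-methylcyclohex-2-en-1-yl]acetic acid (trans) | OC(=O)C[C@@H]1[C@@H](C(C)=O)CCC(C)=C1 | intermediate
10 | (3aR,4S,7R,7aR)-4-acetyl-7-iodo-7-methylhexahydro-1-benzofuran-2(3H)-one | O=C1C[C@@H]2[C@@H](C(C)=O)CC[C@@](C)(I)[C@@H]2O1 | intermediate
11 | methyl 2-[(1R,2R,3R,6S)-6-acetyl-2-hydroxy-3-iodo-3-methylcyclohexyl]acetate | COC(=O)C[C@@H]1[C@@H](C(C)=O)CC[C@@](C)(I)[C@@H]1O | intermediate (not isolated)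
12 | methyl 2-[(1R,2R,3S,6S)-3-acetyl-6-methyl-7-oxabicyclo[4.1.0]heptan-2-yl]acetate | COC(=O)C[C@@H]1[C@@H](C(C)=O)CC[C@]2(C)O[C@H]12 | intermediate
13 | methyl 2-[(1R,2R,3S,6S)-6-methyl-3-(prop-1-en-2-yl)-7-oxabicyclo[4.1.0]heptan-2-yl]acetate | COC(=O)C[C@@H]1[C@@H](C(C)=C)CC[C@]2(C)O[C@H]12 | intermediate
14 | N-methoxy-N-methyl-2-[(1R,2R,3S,6S)-6-methyl-3-(prop-1-en-2-yl)-7-oxabicyclo[4.1.0]heptan-2-yl]acetamide | CON(C)C(=O)C[C@@H]1[C@@H](C(C)=C)CC[C@]2(C)O[C@H]12 | intermediate
15 | 4-[(tert-butyldimethylsilyl)oxy]cyclohexan-1-ol (cis/trans mixture) | CC(C)(C)[Si](C)(C)OC1CCC(O)CC1 | starting material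
16 | [(4-bromocyclohexyl)oxy](tert-butyl)dimethylsilane (cis/trans mixture) | CC(C)(C)[Si](C)(C)OC1CCC(Br)CC1 | intermediate
17 | {4-[(tert-butyldimethylsilyl)oxy]cyclohexyl}magnesium bromide | CC(C)(C)[Si](C)(C)OC1CCC([Mg]Br)CC1 | intermediate (not isolated)
18 | 1-{4-[(tert-butyldimethylsilyl)oxy]cyclohexyl}-2-[(1R,2R,3S,6S)-6-methyl-3-(prop-1-en-2-yl)-7-oxabicyclo[4.1.0]heptan-2-yl]ethan-1-one | O=C(C[C@@H]1[C@@H](C(C)=C)CC[C@]2(C)O[C@H]12)C1CCC(O[Si](C)(C)C(C)(C)C)CC1 | intermediate
19 | tert-butyldimethyl[(4-{3-[(1R,2R,3S,6S)-6-methyl-3-(prop-1-en-2-yl)-7-oxabicyclo[4.1.0]heptan-2-yl]prop-1-en-2-yl}cyclohexyl)oxy]silane | C=C(C[C@@H]1[C@@H](C(C)=C)CC[C@]2(C)O[C@H]12)C1CCC(O[Si](C)(C)C(C)(C)C)CC1 | intermediate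
20 | 4-{3-[(1R,2R,3S,6S)-6-methyl-3-(prop-1-en-2-yl)-7-oxabicyclo[4.1.0]heptan-2-yl]prop-1-en-2-yl}cyclohexan-1-ol | C=C(C[C@@H]1[C@@H](C(C)=C)CC[C@]2(C)O[C@H]12)C1CCC(O)CC1 | intermediate
21 | 4-{3-[(1R,2R,3S,6S)-6-methyl-3-(prop-1-en-2-yl)-7-oxabicyclo[4.1.0]heptan-2-yl]prop-1-en-2-yl}cyclohexan-1-one | C=C(C[C@@H]1[C@@H](C(C)=C)CC[C@]2(C)O[C@H]12)C1CCC(=O)CC1 | intermediate
22 | lithium (4R)-4-{3-[(1R,2R,3S,6S)-6-methyl-3-(prop-1-en-2-yl)-7-oxabicyclo[4.1.0]heptan-2-yl]prop-1-en-2-yl}cyclohex-1-en-1-olate | C=C(C[C@@H]1[C@@H](C(C)=C)CC[C@]2(C)O[C@H]12)[C@@H]1CCC(O[Li])=CC1 | intermediate (not isolated)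
23 | trimethyl{[(4R)-4-{3-[(1R,2R,3S,6S)-6-methyl-3-(prop-1-en-2-yl)-7-oxabicyclo[4.1.0]heptan-2-yl]prop-1-en-2-yl}cyclohex-1-en-1-yl]oxy}silane | C=C(C[C@@H]1[C@@H](C(C)=C)CC[C@]2(C)O[C@H]12)[C@@H]1CCC(O[Si](C)(C)C)=CC1 | intermediate
24 | (2S,4R)-2-bromo-4-{3-[(1R,2R,3S,6S)-6-methyl-3-(prop-1-en-2-yl)-7-oxabicyclo[4.1.0]heptan-2-yl]prop-1-en-2-yl}cyclohexan-1-one (Br axial, trans) | C=C(C[C@@H]1[C@@H](C(C)=C)CC[C@]2(C)O[C@H]12)[C@@H]1CCC(=O)[C@@H](Br)C1 | intermediate (not isolated)
25 | (2R,4R)-2-bromo-4-{3-[(1R,2R,3S,6S)-6-methyl-3-(prop-1-en-2-yl)-7-oxabicyclo[4.1.0]heptan-2-yl]prop-1-en-2-yl}cyclohexan-1-one (Br equatorial, cis) | C=C(C[C@@H]1[C@@H](C(C)=C)CC[C@]2(C)O[C@H]12)[C@@H]1CCC(=O)[C@H](Br)C1 | intermediate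
26 | (1S,2R,4R)-2-bromo-1-methyl-4-{3-[(1R,2R,3S,6S)-6-methyl-3-(prop-1-en-2-yl)-7-oxabicyclo[4.1.0]heptan-2-yl]prop-1-en-2-yl}cyclohexan-1-ol | C=C(C[C@@H]1[C@@H](C(=C)C)CC[C@]2(C)O[C@H]12)[C@@H]1CC[C@](C)(O)[C@H](Br)C1 | target

**Step count**

Total: 16 steps. Longest linear sequence: 15 steps (steps 1–8 and 10–16); step 9 is a one-step side branch.

**Steps most likely to fail**

Step 3. The catalyst may discriminate the two faces of the bound enone incompletely with this 1,3-disubstituted diene, the endo preference may erode, or the electron-rich diene may oligomerise under the strong acid. The fallback keeps the same cycloaddition but moves stereocontrol to an auxiliary. It sets out from 5, which is combined with (4S)-3-acryloyl-4-benzyl-1,3-oxazolidin-2-one F1 and Et2AlCl in CH2Cl2 at -78 °C. The chelated s-cis acrylimide is shielded on its Re face by the benzyl group, so the diene should add endo to the Si face and give methyl 2-[(1S,6R)-6-{[(4S)-4-benzyl-2-oxo-1,3-oxazolidin-3-yl]carbonyl}-3-methylcyclohex-2-en-1-yl]acetate F2. EtSLi (from EtSH and nBuLi, THF, 0 °C) should cleave only the imide and give methyl 2-[(1S,6R)-6-[(ethylsulfanyl)carbonyl]-3-methylcyclohex-2-en-1-yl]acetate F3. Me2CuLi (Et2O, -78 °C) converts the thioester into the methyl ketone without touching the methyl ester, and the fallback comes back to the route at 7.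

Step 15. The bromide exchange may settle at an unfavourable axial/equatorial ratio, and repeated recycling may lose material through elimination of HBr. The fallback sets the equatorial C–Br bond by a kinetic inversion and sets out from 23. MeLi (THF, 0 °C) regenerates the lithium enolate 22, which is hydroxylated at -78 °C with 2-(benzenesulfonyl)-3-phenyloxaziridine. Axial attack should give (2S,4R)-2-hydroxy-4-{3-[(1R,2R,3S,6S)-6-methyl-3-(prop-1-en-2-yl)-7-oxabicyclo[4.1.0]heptan-2-yl]prop-1-en-2-yl}cyclohexan-1-one F4, with the hydroxyl trans to the ring substituent. Appel bromination (CBr4, PPh3, CH2Cl2, 0 °C) then replaces the hydroxyl by bromide with inversion, and the fallback comes back to the route at 25.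

Step 14. The chiral base may select the two α-methylene groups incompletely, which would appear as ring B diastereomers after bromination, or the amide base may attack the oxirane. The fallback replaces the stoichiometric base by enamine catalysis and sets out from 21. The ketone is brominated directly with 4,4-dibromo-2,6-di-tert-butylcyclohexa-2,5-dien-1-one in the presence of a C2-symmetric 4,5-diphenylimidazolidine (20 mol%) and benzoic acid in THF at -30 °C; the catalyst enantiomer is chosen on a model 4-substituted cyclohexanone. The product enters the bromide-exchange stage of step 15, so the fallback comes back to the route at 24; it makes no compound outside the list (none F0).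

Further compounds
F1 | step 3 | (4S)-3-acryloyl-4-benzyl-1,3-oxazolidin-2-one | C=CC(=O)N1C(=O)OC[C@@H]1Cc1ccccc1
F2 | step 3 | methyl 2-[(1S,6R)-6-{[(4S)-4-benzyl-2-oxo-1,3-oxazolidin-3-yl]carbonyl}-3-methylcyclohex-2-en-1-yl]acetate | COC(=O)C[C@@H]1[C@H](C(=O)N2C(=O)OC[C@@H]2Cc2ccccc2)CCC(C)=C1
F3 | step 3 | methyl 2-[(1S,6R)-6-[(ethylsulfanyl)carbonyl]-3-methylcyclohex-2-en-1-yl]acetate | COC(=O)C[C@@H]1[C@H](C(=O)SCC)CCC(C)=C1
F4 | step 15 | (2S,4R)-2-hydroxy-4-{3-[(1R,2R,3S,6S)-6-methyl-3-(prop-1-en-2-yl)-7-oxabicyclo[4.1.0]heptan-2-yl]prop-1-en-2-yl}cyclohexan-1-one | C=C(C[C@@H]1[C@@H](C(C)=C)CC[C@]2(C)O[C@H]12)[C@@H]1CCC(=O)[C@@H](O)C1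
F0 | step 14 | none | none
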